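All runs are simulated for substances that don't exist, and the scatter is random.

**Slow solid.** D enters solution slowly, and that made me doubt the next charge: did raising it from 1.5 M to 2.0 M buy more E by 4.0 min?

| flask | D | remark | time |
|---|---|---|---|
| oak | 1 M | run made earlier |  |
| birch | 1.5 M | run made earlier |  |
| flask | 2.0 M |  | 4.0 min |

- oak (time / min: E / %, Z / %): 1.33: 5.4, 13.8; 2.50: 8.1, 18.9; 4.00: 7.8, 14.6; 5.00: 5.8, 11.6
- birch (time / min: E / %, Z / %): 0.667: 2.1, 6.9; 1.50: 3.6, 10.2; 3.00: 6.7, 13.4; 5.00: 7.9, 16.7

(each reading ± 0.5 percentage points)

1. E at 4.0 min, in percent of the D charged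
2. concentration of Z in solution at 4.0 min, in percent of saturation

- solid, in amounts per volume of the solution: D
- at the start none of D is in solution
- Z is what D becomes in solution
- Z means what is dissolved; the solid is not counted in it

**Shared curve.** I turned the readings into molar terms. Oak showed [E] of 0.0540 M at 1.33 min and birch showed 0.0540 M at 1.50 min, so early on the solution took little notice of the charge, which is zero order in the charge. Later oak dropped off this curve: its Z fell to 14.6 % at 4.00 min, while birch's Z still rose. I judged that a larger charge stays on the curve at least as long as birch did.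

**Birch level.** Halfway between birch's readings at 3.00 min and 5.00 min, [E] reads 0.110 M. That is my birch level, the molar E at the asked time of a solution still fed by solid. It is 7.33 % of a birch charge but 5.48 % of the new one. I decided to charge 2.0 M once, as a test, expecting no gain in [E].

**The forecast.** It gave 6.9 % of E and put [Z] at 62 % of saturation, reasoning that “solid persists, so Z should rise but flatten as it nears saturation”. My figure for E stood lower.

**The result.** The flask gave 5.16 % of E. Its [Z] stood at 28.6 % of saturation.

    Z ⇌ G (K = 2.20, k = 0.00970 /s)
    Z ⇌ X (K = 1.10, k = 0.0120 /s)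
    D ⇌ Z, rate k3*(cs3 - [Z]) while solid is left; crystals form when [Z] > cs3 (solubility = 0.790 M, k = 0.00780 /s)
    Z ⇌ Q (K = 2.40, k = 0.0100 /s)
    Z ⇌ E (K = 0.600, k = 0.0210 /s)
    E ⇌ J (K = 25.0, k = 0.00960 /s)

In this flask D still stood at 41.0 % at 4.00 min. The flask's [E] was 0.103 M against the birch level of 0.110 M, so I went back to 1.5 M.

**Second flask.** For the neighbour charged with 0.80 M, the birch level gave 13.7 %. The computed result for that neighbour was 6.56 %, about half of that, so it was off the curve; its D stood at 0 %.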